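Ring B, the bromocyclohexene C6–C11 (spiro[5.5]undecane numbering), is cut at C6–C7 and at C8=C9, which takes out C7–C8(Br) as a two-carbon unit. The feature exploited is that the spiro carbon C6 is α to a latent ring A ketone (C1) while C9 can be a methyl ketone three bonds away, a 1,4-donor/acceptor pair. In one flask the C6 enolate adds to (1-bromovinyl)triphenylphosphonium bromide and the α-bromo ylide thus born olefinates the C9 ketone: a Michael/Wittig [4+2] annulation that delivers ring B, its vinyl bromide and the quaternary stereocentre. The precursor is a dimedone-type vinylogous ester with a 3-oxobutyl chain at C6 and a recoverable chiral alkoxy group at C3.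

Key step: step 5

Numbering used throughout: ring A = C1 (C–CH3), C2 (=CH), C3 (CHOH), C4 (CHBr), C5 (CMe2). C6 is the spiro carbon. Ring B = C7 (CH2), C8 (CBr), C9 (C–CH3), C10, C11. The monocyclic precursors carry the same locants C1–C6. The CIP descriptor of C6 changes between R and S along the route only because substituent priorities change; the spatial arrangement stays the same.

Assumption: both enantiomers of trans-2-(2-phenylpropan-2-yl)cyclohexan-1-ol are taken as purchasable. The enantiomer that gives (6R)-13 in step 5 is used in step 1.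

Step 1
Reactants: 1 3-chloro-5,5-dimethylcyclohex-2-en-1-one; 2 trans-2-(2-phenylpropan-2-yl)cyclohexan-1-ol (enantiomer as required for (6R)-13)
Product: 3 5,5-dimethyl-3-{[trans-2-(2-phenylpropan-2-yl)cyclohexyl]oxy}cyclohex-2-en-1-one
Conditions: 2, NaH, THF, 0 °C; then 1, 0 °C → rt
Reagents that add atoms: alcohol 2, OC1CCCCC1C(C)(C)c1ccccc1
Why: Addition–elimination (vinylogous acyl substitution) of the sodium alkoxide on the β-chloroenone should give the vinylogous ester without touching the two stereocentres of the auxiliary.

Step 2
Reactants: 3 vinylogous ester; 4 4-iodobut-1-ene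
Product: 5 6-(but-3-en-1-yl)-5,5-dimethyl-3-{[trans-2-(2-phenylpropan-2-yl)cyclohexyl]oxy}cyclohex-2-en-1-one (both C6 epimers)
Conditions: LDA, THF, −78 °C; then 4, DMPU, −78 °C → rt
Reagents that add atoms: 4-iodobut-1-ene (4), C=CCCI
Why: Stork–Danheiser kinetic α′-deprotonation of a 3-alkoxyenone takes place at C6 and is followed by SN2 alkylation with the primary iodide; the configuration at C6 is of no consequence because this carbon is planarised again in step 5.

Step 3
Reactants: 5 butenyl vinylogous ester
Product: 6 5,5-dimethyl-6-(3-oxobutyl)-3-{[trans-2-(2-phenylpropan-2-yl)cyclohexyl]oxy}cyclohex-2-en-1-one (both C6 epimers)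
Conditions: PdCl2 (cat.), CuCl, O2 (1 atm), DMF/H2O, rt
Reagents that add atoms: water, O
Why: Tsuji–Wacker oxidation turns the terminal alkene into the methyl ketone with Markovnikov selectivity under nearly neutral conditions that should leave the push–pull C2=C3 bond and the enol ether untouched.

Step 4
Reactants: 7 vinyltriphenylphosphonium bromide
Product: 9 (1-bromovinyl)triphenylphosphonium bromide, via dibromide salt 8 (not isolated)
Conditions: Br2, CH2Cl2, 0 °C → rt; then Et3N, 0 °C; precipitation with Et2O
Reagents that add atoms: bromine, BrBr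
Why: Bromine addition to the vinyl group is followed by E1cB dehydrobromination, in which the proton α to phosphorus is the most acidic one, so that the β-bromide is expelled and bromine stays on the carbon that bears phosphorus.

Step 5
Reactants: 6 3-oxobutyl vinylogous ester; 9 (1-bromovinyl)triphenylphosphonium bromide
Product: 13 (6R)-8-bromo-5,5,9-trimethyl-3-{[trans-2-(2-phenylpropan-2-yl)cyclohexyl]oxy}spiro[5.5]undeca-2,8-dien-1-one, via silyl enol ether 10 (not isolated), via masked bromo ylide 11 (not isolated), via keto bromo ylide 12 (not isolated)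
Conditions: LDA (1.0 equiv), THF, −78 °C, then TMSCl (1.0 equiv); LDA (1.2 equiv), −78 → −30 °C; 9, THF/DMPU, −78 → 0 °C; AcOH (1.0 equiv), TBAF (1.1 equiv), 0 → 40 °C
Reagents that add atoms: (1-bromovinyl)triphenylphosphonium bromide (9), C=C(Br)[P+](c1ccccc1)(c1ccccc1)c1ccccc1.[Br-]
Why: Proposed new method: after the methyl ketone has been masked in the flask as its kinetic trimethylsilyl enol ether, LDA generates the tetrasubstituted C6 lithium enolate, which adds through carbon to the unsubstituted CH2 terminus of the cationic acceptor 9 (C6–C7 bond) and so creates the α-bromo phosphonium ylide at C8; fluoride/acetic acid then releases the C9 ketone, and the ylide, too weakly basic to enolise it, closes to the oxaphosphetane and expels Ph3P=O (C8=C9 bond). The closest known reaction types are the Michael addition/intramolecular Wittig annulation of keto enolates with vinyltriphenylphosphonium bromide (Schweizer reagent) and the Wittig olefination with α-bromoalkylidene phosphoranes; new are the bromine on the acceptor, the neopentyl quaternary donor carbon and the tetrasubstituted bromoalkene as product. Ring B closes by 6-exo-trig attack of the ylide carbon on the C9 ketone, the only alternative (attack on C1=O) being a four-membered closure. The one new stereocentre, C6, is controlled by the auxiliary: with the C3–O bond s-cis to C2=C3 and the carbinol C–H in the dienolate plane, the cumyl phenyl ring of the alkoxy group stacks over one face of C1–C3, and because the Ph3P+ head of the acceptor has to lie over the enolate oxygen on the face that is attacked, C7 should enter from the open face to give (6R)-13 with the appropriate enantiomer of the auxiliary, the minor C6 epimer being a diastereomer that is removed by chromatography. The step needs selectivity for C6 over the more acidic methyl ketone (secured by the silyl mask), for C- over O-attack (O-adducts revert by β-elimination from the ylide) and survival of the C–Br bond (no transition metal and no strong base after the addition).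

Step 6
Reactants: 13 spiro vinylogous ester
Product: 15 (6R)-8-bromo-1,5,5,9-tetramethylspiro[5.5]undeca-1,8-dien-3-one, via tertiary allylic alcohol 14 (not isolated)
Conditions: MeLi, CeCl3, THF, −78 → 0 °C; then 1 M HCl, THF, 0 °C → rt
Reagents that add atoms: methyllithium, [Li]C; water, O
Why: Stork–Danheiser transposition, in which the weakly basic organocerium reagent adds 1,2 to the hindered C1 ketone without bromine–lithium exchange at C8 and acid ionises the tertiary allylic alcohol to the C3 oxocarbenium ion, whose hydrolysis gives the enone and returns auxiliary 2, C6 remaining untouched.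

Step 7
Reactants: 15 spiro enone
Product: 17 (4S,6S)-4,8-dibromo-1,5,5,9-tetramethylspiro[5.5]undeca-1,8-dien-3-one, via silyl dienol ether 16 (not isolated)
Conditions: LDA, THF, −78 °C; TMSCl; then NBS, THF, −78 → 0 °C
Reagents that add atoms: N-bromosuccinimide, O=C1CCC(=O)N1Br
Why: Kinetic α′-deprotonation of the enone at C4, silylation and electrophilic bromination of the cross-conjugated silyl dienol ether place bromine at C4 anti to the pseudoaxial C5 methyl group of the half-chair that keeps the allylic arm C7 pseudoaxial, after which the bromide relaxes to the equatorial (4S) position; this bias against the spiro centre is only modest, so the (4R) epimer is separated and recycled by epimerisation.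

Step 8
Reactants: 17 α′-bromo enone
Product: 18 (3R,4S,6S)-4,8-dibromo-1,5,5,9-tetramethylspiro[5.5]undeca-1,8-dien-3-ol
Conditions: DIBAL-H, CH2Cl2, −78 °C; Rochelle salt work-up
Reagents that add atoms: none
Why: 1,2-Reduction of the enone, in which hydride comes from the face opposite to the axial C5 methyl group and the equatorial bromine, should give mainly the pseudoaxial (3R) alcohol cis to bromine, and the epimer composition is unimportant because step 9 is stereoconvergent.

Step 9
Reactants: 18 cis-bromohydrin
Product: 19 (3S,4S,6S)-4,8-dibromo-1,5,5,9-tetramethylspiro[5.5]undeca-1,8-dien-3-ol (target)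
Conditions: HClO4 (cat.), THF/H2O, 0 °C → rt
Reagents that add atoms: water, O
Why: Acid-catalysed SN1 allylic substitution (stereoconvergent hydrolysis), in which the C1–C3 allyl cation is captured by water at the less hindered secondary terminus C3 from the same open face that hydride used, anti to the C4 bromine (which can bridge) and to the axial C5 methyl group, so that OH ends trans to Br (3S), which is also the more stable diequatorial isomer.

Compound list
1 | 3-chloro-5,5-dimethylcyclohex-2-en-1-one | O=C1C=C(Cl)CC(C)(C)C1 | starting material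
2 | trans-2-(2-phenylpropan-2-yl)cyclohexan-1-ol (one enantiomer; auxiliary stereochemistry not shown in any of the structures) | OC1CCCCC1C(C)(C)c1ccccc1 | starting material
3 | 5,5-dimethyl-3-{[trans-2-(2-phenylpropan-2-yl)cyclohexyl]oxy}cyclohex-2-en-1-one | O=C1C=C(OC2CCCCC2C(C)(C)c2ccccc2)CC(C)(C)C1 | intermediate
4 | 4-iodobut-1-ene | C=CCCI | starting material
5 | 6-(but-3-en-1-yl) vinylogous ester, both C6 epimers | O=C1C=C(OC2CCCCC2C(C)(C)c2ccccc2)CC(C)(C)C1CCC=C | intermediate
6 | 6-(3-oxobutyl) vinylogous ester, both C6 epimers | O=C1C=C(OC2CCCCC2C(C)(C)c2ccccc2)CC(C)(C)C1CCC(C)=O | intermediate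
7 | vinyltriphenylphosphonium bromide | C=C[P+](c1ccccc1)(c1ccccc1)c1ccccc1.[Br-] | starting material
8 | (1,2-dibromoethyl)triphenylphosphonium bromide | BrCC(Br)[P+](c1ccccc1)(c1ccccc1)c1ccccc1.[Br-] | intermediate
9 | (1-bromovinyl)triphenylphosphonium bromide | C=C(Br)[P+](c1ccccc1)(c1ccccc1)c1ccccc1.[Br-] | intermediate
10 | 6-[3-(trimethylsilyloxy)but-3-en-1-yl] vinylogous ester | O=C1C=C(OC2CCCCC2C(C)(C)c2ccccc2)CC(C)(C)C1CCC(=C)O[Si](C)(C)C | intermediate
11 | (6R) Michael adduct, α-bromo ylide at C8 with the silyl enol ether still in place | O=C1C=C(OC2CCCCC2C(C)(C)c2ccccc2)CC(C)(C)[C@]1(CC(Br)=P(c1ccccc1)(c1ccccc1)c1ccccc1)CCC(=C)O[Si](C)(C)C | intermediate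
12 | (6R) α-bromo ylide with free C9 methyl ketone | O=C1C=C(OC2CCCCC2C(C)(C)c2ccccc2)CC(C)(C)[C@]1(CC(Br)=P(c1ccccc1)(c1ccccc1)c1ccccc1)CCC(C)=O | intermediate
13 | (6R)-8-bromo-5,5,9-trimethyl-3-{[trans-2-(2-phenylpropan-2-yl)cyclohexyl]oxy}spiro[5.5]undeca-2,8-dien-1-one | O=C1C=C(OC3CCCCC3C(C)(C)c3ccccc3)CC(C)(C)[C@]12CCC(C)=C(Br)C2 | intermediate
14 | tertiary allylic alcohol from methyl addition to C1 (C1 configuration open) | CC1(O)C=C(OC3CCCCC3C(C)(C)c3ccccc3)CC(C)(C)[C@]12CCC(C)=C(Br)C2 | intermediate
15 | (6R)-8-bromo-1,5,5,9-tetramethylspiro[5.5]undeca-1,8-dien-3-one | CC1=CC(=O)CC(C)(C)[C@]12CCC(C)=C(Br)C2 | intermediate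
16 | 3-(trimethylsilyloxy) cross-conjugated dienol ether of 15 | CC1=CC(O[Si](C)(C)C)=CC(C)(C)[C@]12CCC(C)=C(Br)C2 | intermediate
17 | (4S,6S)-4,8-dibromo-1,5,5,9-tetramethylspiro[5.5]undeca-1,8-dien-3-one | CC1=CC(=O)[C@@H](Br)C(C)(C)[C@]12CCC(C)=C(Br)C2 | intermediate
18 | (3R,4S,6S)-4,8-dibromo-1,5,5,9-tetramethylspiro[5.5]undeca-1,8-dien-3-ol | CC1=C[C@@H](O)[C@@H](Br)C(C)(C)[C@]12CCC(C)=C(Br)C2 | intermediate
19 | (3S,4S,6S)-4,8-dibromo-1,5,5,9-tetramethylspiro[5.5]undeca-1,8-dien-3-ol | CC1=C[C@H](O)[C@@H](Br)C(C)(C)[C@]12CCC(C)=C(Br)C2 | target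

Total step count: 9. Longest linear sequence: 8 (steps 1, 2, 3, 5, 6, 7, 8, 9).

Steps most likely to fail

1. Step 5 (Proposed new method). Several things may go wrong.
- Carbon–carbon bond formation at the neopentyl C6 may be slower than proton transfer, O-attack, attack on bromine or addition of diisopropylamine to the salt.
- The remote auxiliary may discriminate the enolate faces only weakly.
- Closure to a tetrasubstituted bromoalkene may lag behind decay of the ylide.

The fallback uses known chemistry, spiroannulation of a 3-alkoxyenone by double enolate alkylation. It sets out from 1 and comes back at 15. 4-Methyl-5,6-dihydro-2H-pyran-2-one F1 takes up bromine to give 3,4-dibromo-4-methyltetrahydro-2H-pyran-2-one F2. Et3N removes HBr from it to leave 3-bromo-4-methyl-5,6-dihydro-2H-pyran-2-one F3. DIBAL-H reduces the lactone to (E)-2-bromo-3-methylpent-2-ene-1,5-diol F4, whose alkene geometry is fixed by the former ring. CBr4/PPh3 then gives (E)-1,2,5-tribromo-3-methylpent-2-ene F5. Chloroenone 1 is joined as in step 1 to the auxiliary trans-2-(2-phenylpropan-2-yl)cyclohexan-1-ol F6 (the enantiomer that furnishes (6R)-F9) to give the vinylogous ester F7. LDA and F5 alkylate C6 at the more reactive allylic bromide to give the monoalkylated vinylogous ester F8. A second equivalent of LDA closes C6–C11 by 6-exo-tet displacement of the primary bromide to give the spiro vinylogous ester F9. Here the last bond made at C6 is the one to C11 and not the one to C7, so the auxiliary antipodal to 2 is needed for the same (6R) arrangement. MeLi/CeCl3 gives the tertiary allylic alcohol F10, and dilute HCl as in step 6 then leads to 15.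

2. Step 7. The two faces of the silyl dienol ether differ only through the distant difference between the ring B arms C7 and C11, so facial selectivity at C4 may be poor. Traces of acid or base may also epimerise the α-bromo ketone. The fallback sets out from 13 and comes back at 17, and changes the control element from substrate to auxiliary. Bromine is introduced while the auxiliary still sits next to C4. LDA deprotonates 13 at C4, the only enolisable position left, and TMSCl gives the extended silyl dienol ether F11. NBS brominates its γ-terminus C4 (known γ-bromination of dienol ethers) from the face left open by the auxiliary to give the (4S,6R)-4-bromo spiro vinylogous ester F12. MeLi/CeCl3 gives the brominated tertiary allylic alcohol F13; C4 has no neighbouring C–H, so elimination is excluded. Cold dilute HCl then gives 17.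

3. Step 9. The allyl cation may lose a proton, may be captured at C1, or ionisation may be too slow next to the electron-withdrawing C–Br bond. The fallback sets out from 18 and comes back at 19, and uses SN2 inversion instead of ionisation. Mitsunobu reaction of 18 with chloroacetic acid, PPh3 and DIAD gives the inverted (3S)-chloroacetate F14. K2CO3/MeOH at 0 °C cleaves it fast enough to avoid epoxide formation from the trans-bromohydrin.

Further compounds
F1 | step 5 | 4-methyl-5,6-dihydro-2H-pyran-2-one | CC1=CC(=O)OCC1
F2 | step 5 | 3,4-dibromo-4-methyltetrahydro-2H-pyran-2-one | CC1(Br)CCOC(=O)C1Br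
F3 | step 5 | 3-bromo-4-methyl-5,6-dihydro-2H-pyran-2-one | CC1=C(Br)C(=O)OCC1
F4 | step 5 | (E)-2-bromo-3-methylpent-2-ene-1,5-diol | OC/C(Br)=C(/C)CCO
F5 | step 5 | (E)-1,2,5-tribromo-3-methylpent-2-ene | BrC/C(Br)=C(/C)CCBr
F6 | step 5 | trans-2-(2-phenylpropan-2-yl)cyclohexan-1-ol (antipode of 2) | OC1CCCCC1C(C)(C)c1ccccc1
F7 | step 5 | 5,5-dimethyl-3-{[trans-2-(2-phenylpropan-2-yl)cyclohexyl]oxy}cyclohex-2-en-1-one (antipode of 3) | O=C1C=C(OC2CCCCC2C(C)(C)c2ccccc2)CC(C)(C)C1
F8 | step 5 | 6-[(E)-2,5-dibromo-3-methylpent-2-en-1-yl] derivative of F7 | O=C1C=C(OC2CCCCC2C(C)(C)c2ccccc2)CC(C)(C)C1C/C(Br)=C(/C)CCBr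
F9 | step 5 | (6R)-8-bromo-5,5,9-trimethyl-3-{[trans-2-(2-phenylpropan-2-yl)cyclohexyl]oxy}spiro[5.5]undeca-2,8-dien-1-one (diastereomer of 13, with auxiliary F6 in place of 2) | O=C1C=C(OC3CCCCC3C(C)(C)c3ccccc3)CC(C)(C)[C@]12CCC(C)=C(Br)C2
F10 | step 5 | tertiary allylic alcohol from methyl addition to F9 (as 14, but with auxiliary F6) | CC1(O)C=C(OC3CCCCC3C(C)(C)c3ccccc3)CC(C)(C)[C@]12CCC(C)=C(Br)C2
F11 | step 7 | 1-(trimethylsilyloxy) extended dienol ether of 13 | C[Si](C)(C)OC1=CC(OC3CCCCC3C(C)(C)c3ccccc3)=CC(C)(C)[C@]12CCC(C)=C(Br)C2
F12 | step 7 | (4S,6R)-4,8-dibromo-5,5,9-trimethyl-3-{[trans-2-(2-phenylpropan-2-yl)cyclohexyl]oxy}spiro[5.5]undeca-2,8-dien-1-one | O=C1C=C(OC3CCCCC3C(C)(C)c3ccccc3)[C@@H](Br)C(C)(C)[C@]12CCC(C)=C(Br)C2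
F13 | step 7 | tertiary allylic alcohol from methyl addition to F12 | CC1(O)C=C(OC3CCCCC3C(C)(C)c3ccccc3)[C@@H](Br)C(C)(C)[C@]12CCC(C)=C(Br)C2
F14 | step 9 | (3S,4S,6S)-4,8-dibromo-1,5,5,9-tetramethylspiro[5.5]undeca-1,8-dien-3-yl chloroacetate | CC1=C[C@H](OC(=O)CCl)[C@@H](Br)C(C)(C)[C@]12CCC(C)=C(Br)C2
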